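The numbers of this flask come from no measurement.

If the flask below has come to rest by the asked time, its state follows from a balance on J and the two equilibrium constants, with no rate constant in it.

    J + J ⇌ J2 (K1 = 8.3 M⁻¹, k1 = 0.0019 M⁻¹ s⁻¹)
    J2 ⇌ Q (K2 = 0.39, k2 = 1.7 × 10⁻⁴ s⁻¹)
    J + D → J.D (k3 = 1.2 M⁻¹ s⁻¹)

J 0.064 M (fed, over 1.5 h); D 1.28 mM; time 15 h

- percentages count the J that a species holds: one J2 or Q counts as two
- a step written with two of one species runs at k times the square of its concentration and takes two of it each time
- the reaction counts as stopped when no species that holds the J changes by six tenths of a point or more over the second half of the time
- run time (flask): 15 h

1. the state of affairs at 15 h: stopped, and by what, or still going (all of J has reacted / forward and back rates have come level / it is still moving)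
2. share of the J used up at 15 h
3. J2 at 15 h, in percent of the J charged

D, the limiting reagent of step 3, is the smaller charge, 1.28 mM against 0.064 M of J. The half-life of J by that step, with D held at its charge, is 0.13 h, shorter than the 15 h of the run. So the reckoning counts D as taking its own amount of J out, with 0.0627 M of J remaining for pairing. The bench rule for a dilute dimerisation counts this J as free and sets c(J2) at the equilibrium constant of step 1 times the square of c(J). Here that rule puts 102% of the charge into J2, more than was charged. Its border is the pairing number: twice the equilibrium constant of step 1, times one plus that of step 2, times the J remaining. This counts the J held in J2 and Q per free J, were c(J) to stand at the remaining J. The rule needs this number well below one, but in this flask it is 1.45.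

With f as the free share of the remaining J, the balance reads f plus the pairing number times f squared equals one. Its root gives f = 55.5%, so c(J) = 0.0348 M. The hand reckoning therefore commits to 45.6% of the J used up and 31.4% as J2. The back half-life of step 1, 0.841 h, and the relaxation half-life of J2 and Q by step 2, 0.318 h, are both short against 15 h, so the reckoning expects level rates.

The forecast says that forward and back rates have come level, with 45.6% of the J used up and 31.4% as J2, holding that “The slowest relaxation time is only a couple of hours at most”.

The state of the flask at 15 h is that forward and back rates have come level, with 45.6% of the J used up and 31.4% as J2. No share in it moves by more than 0.0099 percentage points over the second half of the time. Its pairing number of 1.45 gives a free share of 55.5% of the remaining J, which is 54.4% of the charge, and the flask holds 54.4% of the charge as J. The neighbour flask with 0.26 M of J has a pairing number of 5.97, which gives a free share of 33.4% of its remaining J, or 33.2% of its charge. That neighbour flask holds 33.2% of its charge as J and 47.7% as J2 at 15 h.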